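## Retrosynthetic overview

1. The 1,4-benzoquinone (ring B) is taken apart last, into three components: a terminal 2-ethynylfuran (ring carbons C2–C3), one CO (C1) and the three-carbon alkenyl(methoxy)carbene ligand of a chromium complex (C4–C5–C6). A Dötz benzannulation with oxidative work-up then gives the quinone directly.
2. Enabling feature: in ring B the carbonyl carbons C1 and C4 are para, C2 carries the furan α-carbon, and C3, C5 and C6 are CH. This is the pattern that CO, a terminal alkyne and a vinylcarbene deliver, and because C5 and C6 are unsubstituted, either insertion sense of the alkyne ends in the same quinone.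
3. The ethynylfuran comes from furan-3-carbaldehyde: C5 iodination, asymmetric allylation (sets the S centre), cross-metathesis to the 4-methylpent-3-enyl chain, esterification, Sonogashira coupling and desilylation.
4. The carbene complex comes in one step from (E)-(2-bromoethenyl)trimethylsilane, Cr(CO)6 and MeOTf.
5. Ring order: the furan (ring A) is bought intact; ring B is the only ring made and is closed in the last step.

Key step: step 8

Remark on the chemistry: furan-3-carbaldehyde, 3-methylbut-2-enoic acid, ethynyltrimethylsilane, (E)-(2-bromoethenyl)trimethylsilane and Cr(CO)6 are taken as commercial. The trimethylsilyl group on the vinyl terminus of the carbene complex is a temporary placeholder for hydrogen and is lost again inside the key step. (−)-Ipc2B(allyl) means the reagent derived from (+)-α-pinene.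

## Route

Step 1
Reactants: 1 furan-3-carbaldehyde
Product: 5 5-iodofuran-3-carbaldehyde, via lithium morpholide adduct 2 (not isolated), via C5-lithiated adduct 3 (not isolated), via iodinated adduct 4 (not isolated)
Conditions: morpholine, n-BuLi, THF, −78 °C; s-BuLi, −78 °C; I2, THF, −78 → 0 °C; H2O
Reagents that add atoms: iodine, II
Why: Directed lithiation of an aldehyde masked in situ as its α-amino alkoxide: the bulky, non-chelating morpholine adduct protects the formyl group and shields C2, so s-BuLi should remove the proton at the remote α-position C5, and iodinolysis followed by hydrolytic unmasking should give the 2,4-disubstituted furan.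

Step 2
Reactants: 5 5-iodofuran-3-carbaldehyde
Product: 7 (S)-1-(5-iodofuran-3-yl)but-3-en-1-ol, via borinate ester 6 (not isolated)
Conditions: (−)-Ipc2B(allyl), Et2O, −78 °C; then NaOH, H2O2, H2O, 0 °C → rt
Reagents that add atoms: (−)-B-allyldiisopinocampheylborane, C=CCB([C@H]1[C@H](C)[C@H]2C[C@@H](C1)C2(C)C)[C@H]1[C@H](C)[C@H]2C[C@@H](C1)C2(C)C
Why: Brown asymmetric allylboration through a chair-like Zimmerman–Traxler transition state, in which the (+)-α-pinene-derived reagent should deliver allyl to the Si face of the aldehyde, which for a carbinol whose furyl group outranks the allyl group means the S configuration.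

Step 3
Reactants: 7 (S)-1-(5-iodofuran-3-yl)but-3-en-1-ol
Product: 8 (S)-1-(5-iodofuran-3-yl)-4-methylpent-3-en-1-ol
Conditions: (H2IMes)(PCy3)Cl2Ru=CHPh (second-generation Grubbs catalyst, cat.), 2-methylbut-2-ene/CH2Cl2, 40 °C
Reagents that add atoms: 2-methylbut-2-ene, CC=C(C)C
Why: Olefin cross-metathesis with a large excess of 2-methylbut-2-ene should transfer an isopropylidene unit to the terminal alkene with loss of propene, the free homoallylic hydroxyl and the iodofuran being tolerated by the ruthenium carbene and the stereocenter not being involved.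

Step 4
Reactants: 8 (S)-1-(5-iodofuran-3-yl)-4-methylpent-3-en-1-ol; 9 3-methylbut-2-enoic acid
Product: 10 (S)-1-(5-iodofuran-3-yl)-4-methylpent-3-en-1-yl 3-methylbut-2-enoate
Conditions: DCC, DMAP (cat.), CH2Cl2, 0 °C → rt
Reagents that add atoms: none
Why: Steglich esterification (carbodiimide activation, DMAP acyl transfer) acylates the secondary furylic alcohol at oxygen under neutral conditions, so the C–O bond at the stereocenter is untouched and the S configuration is retained.

Step 5
Reactants: 10 (S)-1-(5-iodofuran-3-yl)-4-methylpent-3-en-1-yl 3-methylbut-2-enoate; 11 ethynyltrimethylsilane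
Product: 12 (S)-4-methyl-1-{5-[(trimethylsilyl)ethynyl]furan-3-yl}pent-3-en-1-yl 3-methylbut-2-enoate
Conditions: PdCl2(PPh3)2 (cat.), CuI (cat.), Et3N, THF, rt
Reagents that add atoms: none
Why: Sonogashira coupling, in which zerovalent palladium should insert into the reactive 2-iodofuran C–I bond at room temperature and the copper acetylide of 11 transmetalates, while the ester, the alkene and the stereocenter are inert to the amine base.

Step 6
Reactants: 12 (S)-4-methyl-1-{5-[(trimethylsilyl)ethynyl]furan-3-yl}pent-3-en-1-yl 3-methylbut-2-enoate
Product: 13 (S)-1-(5-ethynylfuran-3-yl)-4-methylpent-3-en-1-yl 3-methylbut-2-enoate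
Conditions: Bu4NF, AcOH, THF, 0 °C
Reagents that add atoms: none
Why: Fluoride-induced protodesilylation of the alkynylsilane is fast at 0 °C, and the acetic acid buffer keeps the medium non-basic so that the ester and the furylic stereocenter should survive.

Step 7
Reactants: 14 (E)-(2-bromoethenyl)trimethylsilane; 15 Cr(CO)6
Product: 18 pentacarbonyl{methoxy[(E)-2-(trimethylsilyl)ethenyl]methylidene}chromium (CO)5Cr=C(OMe)CH=CHSiMe3, via vinyllithium 16 (not isolated), via lithium acylchromate 17 (not isolated)
Conditions: t-BuLi (2 equiv), Et2O, −78 °C; Cr(CO)6, Et2O, −78 °C → rt; MeOTf, CH2Cl2, 0 °C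
Reagents that add atoms: methyl trifluoromethanesulfonate, COS(=O)(=O)C(F)(F)F
Why: Fischer carbene synthesis, in which bromine–lithium exchange with retention of the E geometry gives the vinyllithium, this adds to a CO ligand of Cr(CO)6, and O-methylation of the acylchromate gives the alkoxycarbene complex, whose β-silyl group suppresses the polymerisation that plagues the parent vinyl complex.

Step 8
Reactants: 13 (S)-1-(5-ethynylfuran-3-yl)-4-methylpent-3-en-1-yl 3-methylbut-2-enoate; 18 pentacarbonyl{methoxy[(E)-2-(trimethylsilyl)ethenyl]methylidene}chromium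
Product: 20 (S)-1-[5-(3,6-dioxocyclohexa-1,4-dien-1-yl)furan-3-yl]-4-methylpent-3-en-1-yl 3-methylbut-2-enoate (CNP0314322.1), via aryl silyl ether 19 (not isolated)
Conditions: THF, 50 °C, Ar; then (NH4)2Ce(NO3)6, MeCN/H2O, 0 °C
Reagents that add atoms: water, O
Why: Dötz benzannulation: thermal loss of one CO from 18 lets the terminal alkyne of 13 insert into the chromium–carbene bond, a CO ligand then inserts to give a chromium-bound dienylketene, this closes the six-membered ring by 6π-electrocyclisation between the ketene carbon and the silyl-bearing vinyl carbon, and a 1,3 carbon-to-oxygen silyl shift aromatises the cyclohexadienone to 19. The closest known reaction type is the benzannulation of alkenyl(alkoxy)carbene complexes of zerovalent chromium with terminal aryl alkynes followed by oxidative work-up to the quinone, including the use of trans-β-silylvinyl complexes as stable equivalents of the parent vinyl complex. The ring is closed at a carbon–carbon bond (C1–C6 of the new arene) in a formal [3+2+1] assembly of three carbene-ligand carbons, two alkyne carbons and one carbon monoxide, so three C–C bonds and both oxygen-bearing carbons arise in one operation. No stereocenter is formed, and the S centre of 13 is not touched under these neutral, non-basic conditions. The step needs chemoselectivity for phenol-type annulation over cyclobutenone or two-alkyne products, which the alkenyl (not aryl) carbene and the donor solvent should secure, whereas the sense of alkyne insertion is immaterial because C5 and C6 carry only hydrogen and both orientations converge on the same 2-substituted quinone. In the same flask (NH4)2Ce(NO3)6 should oxidise the 4-methoxyaryl silyl ether, the most electron-rich site, to the quinone at 0 °C with loss of methanol and trimethylsilanol, strip chromium from the arene, and leave the furan, the trisubstituted alkene and the ester intact.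

## Compound list

1 | furan-3-carbaldehyde | O=Cc1ccoc1 | starting material
2 | lithium (furan-3-yl)(morpholin-4-yl)methanolate | [Li]OC(c1ccoc1)N1CCOCC1 | intermediate
3 | lithium (5-lithiofuran-3-yl)(morpholin-4-yl)methanolate | [Li]OC(c1coc([Li])c1)N1CCOCC1 | intermediate
4 | lithium (5-iodofuran-3-yl)(morpholin-4-yl)methanolate | [Li]OC(c1coc(I)c1)N1CCOCC1 | intermediate
5 | 5-iodofuran-3-carbaldehyde | O=Cc1coc(I)c1 | intermediate
6 | (S)-1-(5-iodofuran-3-yl)but-3-en-1-yl diisopinocampheylborinate | C=CC[C@H](OB([C@H]1[C@H](C)[C@H]2C[C@@H](C1)C2(C)C)[C@H]1[C@H](C)[C@H]2C[C@@H](C1)C2(C)C)c1coc(I)c1 | intermediate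
7 | (S)-1-(5-iodofuran-3-yl)but-3-en-1-ol | C=CC[C@H](O)c1coc(I)c1 | intermediate
8 | (S)-1-(5-iodofuran-3-yl)-4-methylpent-3-en-1-ol | CC(C)=CC[C@H](O)c1coc(I)c1 | intermediate
9 | 3-methylbut-2-enoic acid | CC(C)=CC(=O)O | starting material
10 | (S)-1-(5-iodofuran-3-yl)-4-methylpent-3-en-1-yl 3-methylbut-2-enoate | CC(C)=CC[C@H](OC(=O)C=C(C)C)c1coc(I)c1 | intermediate
11 | ethynyltrimethylsilane | C#C[Si](C)(C)C | starting material
12 | (S)-4-methyl-1-{5-[(trimethylsilyl)ethynyl]furan-3-yl}pent-3-en-1-yl 3-methylbut-2-enoate | CC(C)=CC[C@H](OC(=O)C=C(C)C)c1coc(C#C[Si](C)(C)C)c1 | intermediate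
13 | (S)-1-(5-ethynylfuran-3-yl)-4-methylpent-3-en-1-yl 3-methylbut-2-enoate | CC(C)=CC[C@H](OC(=O)C=C(C)C)c1coc(C#C)c1 | intermediate
14 | (E)-(2-bromoethenyl)trimethylsilane | C[Si](C)(C)/C=C/Br | starting material
15 | chromium hexacarbonyl Cr(CO)6 | O=C=[Cr](=C=O)(=C=O)(=C=O)(=C=O)=C=O | starting material
16 | (E)-[2-(trimethylsilyl)ethenyl]lithium | [Li]/C=C/[Si](C)(C)C | intermediate
17 | lithium pentacarbonyl[(E)-3-(trimethylsilyl)propenoyl]chromate | [Li]OC(/C=C/[Si](C)(C)C)=[Cr](=C=O)(=C=O)(=C=O)(=C=O)=C=O | intermediate
18 | pentacarbonyl{methoxy[(E)-2-(trimethylsilyl)ethenyl]methylidene}chromium | COC(/C=C/[Si](C)(C)C)=[Cr](=C=O)(=C=O)(=C=O)(=C=O)=C=O | intermediate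
19 | (S)-1-{5-[5-methoxy-2-(trimethylsilyloxy)phenyl]furan-3-yl}-4-methylpent-3-en-1-yl 3-methylbut-2-enoate | CC(C)=CC[C@H](OC(=O)C=C(C)C)c1coc(-c2cc(OC)ccc2O[Si](C)(C)C)c1 | intermediate
20 | (S)-1-[5-(3,6-dioxocyclohexa-1,4-dien-1-yl)furan-3-yl]-4-methylpent-3-en-1-yl 3-methylbut-2-enoate (CNP0314322.1) | CC(C)=CC[C@H](OC(=O)C=C(C)C)c1coc(C2=CC(=O)C=CC2=O)c1 | target

## Step count and risks

Total step count: 8 steps.
Longest linear sequence: 7 steps (steps 1–6 and 8); step 7 is a one-step side branch.

Steps most likely to fail:

1. Step 8 (benzannulation and oxidation). The carbene complex may be consumed unproductively, by oligomerisation, by incorporation of two alkyne units before CO insertion, or by incomplete silyl transfer, so that little arene is formed. The fallback sets out from 10 and comes back at 20. Suzuki–Miyaura coupling of 10 with (2,5-dimethoxyphenyl)boronic acid (Pd(PPh3)4, K3PO4, THF/H2O, 50 °C) should give (S)-1-[5-(2,5-dimethoxyphenyl)furan-3-yl]-4-methylpent-3-en-1-yl 3-methylbut-2-enoate F1. Oxidative demethylation of F1 with (NH4)2Ce(NO3)6 in MeCN/H2O at 0 °C should then deliver 20. In this variant the six-membered ring is bought and not built.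

2. Step 1 (C5 iodination). Deprotonation may occur at C2 instead of C5, or s-BuLi may attack the masked formyl carbon, giving the wrong regioisomer or an alcohol. The fallback sets out from 1 and comes back at 5. It replaces directed metalation by electrophilic aromatic substitution under electronic control: N-iodosuccinimide with CF3CO2H in MeCN at rt should iodinate 1 at C5, the α-position that is not conjugated with the formyl group, and give 5 directly. This fallback makes no compound outside the list (entry F0).

3. Step 4 (esterification). γ-Deprotonation of the activated acyl species may lead through a vinylketene to the deconjugated 3-methylbut-3-enoate, or the furylic C–O bond may ionise with erosion of configuration. The fallback sets out from 8 and comes back at 10. Acylation of 8 with 2-(diethoxyphosphoryl)acetic acid (DCC, DMAP, CH2Cl2), an acid that cannot deconjugate, should give (S)-1-(5-iodofuran-3-yl)-4-methylpent-3-en-1-yl 2-(diethoxyphosphoryl)acetate F2. Horner–Wadsworth–Emmons olefination of F2 with acetone (NaH, THF, 0 °C → rt) then builds the 3-methylbut-2-enoate double bond in place and should give 10.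

## Further compounds

F1 | step 8 | (S)-1-[5-(2,5-dimethoxyphenyl)furan-3-yl]-4-methylpent-3-en-1-yl 3-methylbut-2-enoate | CC(C)=CC[C@H](OC(=O)C=C(C)C)c1coc(-c2cc(OC)ccc2OC)c1
F0 | step 1 | none | none
F2 | step 4 | (S)-1-(5-iodofuran-3-yl)-4-methylpent-3-en-1-yl 2-(diethoxyphosphoryl)acetate | CCOP(=O)(CC(=O)O[C@@H](CC=C(C)C)c1coc(I)c1)OCC
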